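Per litre and per hour, the gas can put at most 0.625 M h⁻¹ of coupling partner into solution: the transfer coefficient times the saturation concentration, reached with none dissolved, as at the start.

the same everywhere: gas 31 mM (held); time 2.0 h

| run | substrate |
|---|---|
| autumn | 0.25 M |
| winter | 0.40 M |
| midnight | 0.60 M |

- [target] at the end for autumn, winter, midnight, in this order
- the shape of the row from first to last (rises, then falls / hardly changes / falls, then rises / rises all the way / falls all the way)

- at the start none of coupling partner is dissolved
- "hardly changes" means that all values lie within two and a half points (for a concentration: within two and a half percent of the largest)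
- run time (autumn): 2.0 h

    coupling partner + intermediate A → intermediate B (k1 = 0.012 L mol⁻¹ s⁻¹)
    intermediate D → side product (k2 = 1.3 × 10⁻⁴ s⁻¹)
    intermediate B ⇌ intermediate C (K3 = 0.36, k3 = 0.0013 s⁻¹)
    intermediate C → target (k4 = 5.9 × 10⁻⁴ s⁻¹)
    intermediate C ⇌ intermediate D (K5 = 0.14, k5 = 0.035 s⁻¹)
    gas ⇌ coupling partner, rate k6*(csat - [coupling partner]) (k6 = 0.0056 s⁻¹, csat = 31 mM)
    substrate + coupling partner → intermediate A (k7 = 0.18 L mol⁻¹ s⁻¹)

I kept a ledger for substrate, the limiting reagent, following what it cost and where it went.

First entry: substrate takes one coupling partner and becomes intermediate A. In autumn, with substrate as charged, the coupling partner's half-life against this step alone was 0.26 min, shorter than that of its transfer, so I booked the supply here first. I divided each charge by the ceiling: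

t× = 0.400 h (autumn), 0.640 h (winter), 0.960 h (midnight)

This is the crossing time, the earliest moment at which this entry can be paid and control can pass to the second addition.

Second entry: intermediate A takes another coupling partner and becomes intermediate B. I balanced transfer against this use, with intermediate A at the charge, which gave a first-order constant a for each flask:

a = 0.872 h⁻¹, 0.721 h⁻¹, 0.586 h⁻¹

Third entry: intermediates B, C and D form one pool. Target leaves from intermediate C, and I let the pool drain at

L = k4 K3/(1 + K3 + K3 K5) = 0.542 h⁻¹

Here k4 is the constant of the step to target, and K3 and K5 are the equilibrium constants of the exchanges. In autumn the exchange of B with C relaxes in 2.35 min, shorter than the half-life of this drain, so I held the pool in balance. I left the side product out of the books, at 3.08% of the drain.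

Closing the books: with T the run time minus t× and cA the charge of substrate, the target is

cA [1 − (a e^(−LT) − L e^(−aT))/(a − L)]

My marks for the row, counted from the earliest crossing, were 0.0742 M, 0.0834 M and 0.0704 M. Winter stood higher than the other two, so the shape I committed to was: rises, then falls.

The forecast gave 0.068 M, 0.07 M and 0.059 M, a shape of rises, then falls, holding that “the higher loading gives more intermediate but less time to convert it”.

The simulation gave 0.0665 M, 0.0748 M and 0.0628 M, a shape of rises, then falls.

In autumn at 0.474 h, just past the crossing time of 0.400 h, substrate's half-life by the first addition was 0.097 h, shorter than the 1.5 h of intermediate A by the second. At midnight, whose crossing time is 0.960 h, the flask at 1.00 h still held 14.1% of its charge as substrate and 78.9% as intermediate A.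

The numbers come from no measurement; the result is computed.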